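The cis-fused 3,7-dioxabicyclo[3.3.0]octane is cut at C8–C8' and at C7'–O. This works because its four contiguous stereocentres C7, C8, C8' and C7' sit on one unbroken path that an acyclic C7 sinapyl ether of a C8–C9 epoxide already contains. In one flask Cp2TiCl opens the epoxide to the C8 radical, which closes ring 1 (C7–O–C9'–C8'–C8). Iodine then lets the C9 alkoxide close ring 2 (C7'–O–C9–C8–C8'). Two rings, two bonds and three stereocentres thus arise under control of C7 alone. The precursor is this epoxy ether, with the finished erythro C7''–C9'' chain on O4 of ring B and every hydroxyl silylated.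

Key step: step 17

Remarks on the chemistry
- Numbering: ring B–C7–C8–C9 and syringyl–C7'–C8'–C9' are joined at C8–C8', with ethers C7–O–C9' and C7'–O–C9. Ring A–C7''–C8''–C9'' is attached through C8''–O–C4 of ring B.
- The target reads 7R,8S,7'R,8'S, with both aryl groups on the convex face. The side chain is 7''R,8''S, which is the erythro (anti) pair.
- C7 is labelled S in the epoxy compounds and R in the bicycle. The spatial arrangement is the same; only the priority of C8 changes.
- Protecting groups:
  - Both phenols carry TIPS, because aryl TBS ethers can pass their silyl group to an alkoxide during the etherification.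
  - The side-chain diol carries two TBS ethers instead of a ketal. One buffered fluoride step then ends the synthesis, and no acid meets the ionisable centres C7, C7' and C7''.
- Ring B enters as an aryl bromide. An aldehyde, free or masked as an acetal, would not be safe under boron enolisation. The bromide becomes the C7 carbinol in one step.
- For O-aryl glycolate imides only the syn boron aldol is established. The erythro pair is therefore reached by syn aldol and inversion at C7''.
- Assumption: the remote side-chain centres do not disturb reagent control in the Sharpless step.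
- In the SMILES of the two titanium intermediates the Cp rings are drawn sigma-bound, only to give a valid string.

Step 1
Reactants: 1 4-bromo-2-methoxyphenol; 2 bromoacetic acid
Product: 3 (4-bromo-2-methoxyphenoxy)acetic acid
Conditions: NaOH, H2O, reflux; then HCl to pH 1
Reagents that add atoms: none
Why: Williamson ether synthesis, in which the phenoxide displaces bromide from bromoacetate by SN2 as is routine for aryloxyacetic acids, while the aryl bromide is inert.

Step 2
Reactants: 3 (4-bromo-2-methoxyphenoxy)acetic acid; 4 (R)-4-benzyl-1,3-oxazolidin-2-one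
Product: 6 (4R)-4-benzyl-3-[(4-bromo-2-methoxyphenoxy)acetyl]-1,3-oxazolidin-2-one, via mixed pivalic anhydride 5 (not isolated)
Conditions: t-BuCOCl, Et3N, THF, −20 °C; then 4, LiCl, −20 °C → rt
Reagents that add atoms: none
Why: N-acylation through a mixed anhydride, in which LiCl and Et3N let the carbamate nitrogen attack the less hindered aryloxyacetyl carbonyl of 5 without touching the auxiliary stereocentre.

Step 3
Reactants: 7 vanillin
Product: 8 3-methoxy-4-(triisopropylsilyloxy)benzaldehyde
Conditions: TIPSCl, imidazole, DMF, rt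
Reagents that add atoms: chlorotriisopropylsilane (TIPSCl), CC(C)[Si](Cl)(C(C)C)C(C)C
Why: Imidazole-promoted silyl ether formation on an acidic phenol, with TIPS chosen because it must later withstand hydride, organolithium and alkoxide reagents.

Step 4
Reactants: 6 aryloxyacetyl imide; 8 3-methoxy-4-(triisopropylsilyloxy)benzaldehyde
Product: 10 syn aldol adduct (4R)-4-benzyl-3-{(2R,3S)-2-(4-bromo-2-methoxyphenoxy)-3-hydroxy-3-[3-methoxy-4-(triisopropylsilyloxy)phenyl]propanoyl}-1,3-oxazolidin-2-one, via Z boron enolate 9 (not isolated)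
Conditions: n-Bu2BOTf, Et3N, CH2Cl2, −78 → 0 °C; 8, −78 → 0 °C; then pH 7 buffer, MeOH, H2O2, 0 °C
Reagents that add atoms: none
Why: Evans syn aldol, established for aryloxyacetyl imides with alkoxybenzaldehydes, in which enolate 9 reacts through a closed chair transition state and the benzyl group of the (R)-auxiliary shields one face, so that C8'' is set as needed (2R in the imide, 8''S after reduction) and C7'' as S (threo pair).

Step 5
Reactants: 10 syn aldol adduct
Product: 11 threo diol (1S,2S)-2-(4-bromo-2-methoxyphenoxy)-1-[3-methoxy-4-(triisopropylsilyloxy)phenyl]propane-1,3-diol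
Conditions: LiBH4, MeOH (1 equiv), THF, 0 °C
Reagents that add atoms: none
Why: Reductive removal of the auxiliary, in which LiBH4 reduces the exocyclic imide carbonyl to the C9'' alcohol without touching C7'', C8'', the aryl bromide or the aryl silyl ether.

Step 6
Reactants: 11 threo diol
Product: 12 threo C9'' silyl ether (1S,2S)-2-(4-bromo-2-methoxyphenoxy)-3-(tert-butyldimethylsilyloxy)-1-[3-methoxy-4-(triisopropylsilyloxy)phenyl]propan-1-ol
Conditions: TBSCl (1.05 equiv), imidazole, CH2Cl2, 0 °C
Reagents that add atoms: tert-butyldimethylsilyl chloride (TBSCl), CC(C)(C)[Si](C)(C)Cl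
Why: Selective silylation, since the primary C9'' hydroxyl reacts far faster with TBSCl than the hindered secondary benzylic C7'' hydroxyl.

Step 7
Reactants: 12 threo C9'' silyl ether
Product: 13 erythro 4-nitrobenzoate (1R,2S)-2-(4-bromo-2-methoxyphenoxy)-3-(tert-butyldimethylsilyloxy)-1-[3-methoxy-4-(triisopropylsilyloxy)phenyl]propyl 4-nitrobenzoate
Conditions: 4-nitrobenzoic acid, PPh3, DIAD, toluene, −20 → 0 °C
Reagents that add atoms: 4-nitrobenzoic acid, O=C(O)c1ccc(cc1)[N+](=O)[O-]
Why: Mitsunobu inversion, known for aryl glycerol aryl ethers of this kind, in which the carboxylate displaces the C7'' alkoxyphosphonium group by SN2 and turns 7''S into 7''R (threo into erythro), while toluene and low temperature hold back ionisation of the electron-rich benzylic centre.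

Step 8
Reactants: 13 erythro 4-nitrobenzoate
Product: 14 erythro alcohol (1R,2S)-2-(4-bromo-2-methoxyphenoxy)-3-(tert-butyldimethylsilyloxy)-1-[3-methoxy-4-(triisopropylsilyloxy)phenyl]propan-1-ol
Conditions: K2CO3 (cat.), MeOH–THF, 0 °C
Reagents that add atoms: none
Why: Base-catalysed transesterification at the acyl carbon of the activated ester, so that the C7''–O bond and the 7''R configuration stay intact and the short cold treatment spares the aryl TIPS ether.

Step 9
Reactants: 14 erythro alcohol
Product: 15 erythro bis-TBS aryl bromide (1R,2S)-2-(4-bromo-2-methoxyphenoxy)-1,3-bis(tert-butyldimethylsilyloxy)-1-[3-methoxy-4-(triisopropylsilyloxy)phenyl]propane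
Conditions: TBSOTf, 2,6-lutidine, CH2Cl2, −78 → 0 °C
Reagents that add atoms: tert-butyldimethylsilyl triflate (TBSOTf), CC(C)(C)[Si](C)(C)OS(=O)(=O)C(F)(F)F
Why: Silylation with a silyl triflate, which takes place at the oxygen of the hindered C7'' hydroxyl and does not break its C–O bond.

Step 10
Reactants: 15 erythro bis-TBS aryl bromide; 16 acrolein
Product: 18 allylic alcohol 1-{4-[(1R,2S)-1,3-bis(tert-butyldimethylsilyloxy)-1-(3-methoxy-4-triisopropylsilyloxyphenyl)propan-2-yloxy]-3-methoxyphenyl}prop-2-en-1-ol as both C7 epimers, via aryllithium 17 (not isolated)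
Conditions: n-BuLi, THF, −78 °C; 16 (freshly distilled), −78 °C; then H2O
Reagents that add atoms: none
Why: Bromine–lithium exchange and 1,2-addition of the aryllithium to acrolein, where exchange at −78 °C is much faster than attack on silyl ethers and the new C7 carbinol should form without facial bias because the side-chain centres are remote.

Step 11
Reactants: 18 allylic alcohol (both C7 epimers)
Product: 19 epoxy alcohol (7S,8R,7''R,8''S), ring B–CH(OH)–oxirane with erythro C7/C8
Conditions: Ti(OiPr)4 (0.2 equiv), L-(+)-DIPT (0.24 equiv), t-BuOOH (0.5 equiv), 4 Å molecular sieves, CH2Cl2, −20 °C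
Reagents that add atoms: tert-butyl hydroperoxide, CC(C)(C)OO
Why: Sharpless asymmetric epoxidation run as a kinetic resolution, in which the 7R carbinol epimer is the fast one with L-(+)-DIPT and should give the erythro epoxy alcohol, while the 7S epimer stays an allylic alcohol and is removed by chromatography, so that C7 is fixed here.

Step 12
Reactants: 20 syringaldehyde
Product: 21 3,5-dimethoxy-4-(triisopropylsilyloxy)benzaldehyde
Conditions: TIPSCl, imidazole, DMAP (cat.), DMF, 40 °C
Reagents that add atoms: chlorotriisopropylsilane (TIPSCl), CC(C)[Si](Cl)(C(C)C)C(C)C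
Why: Silyl ether formation, in which the acidity of the phenol offsets the hindrance of the two ortho methoxy groups.

Step 13
Reactants: 21 3,5-dimethoxy-4-(triisopropylsilyloxy)benzaldehyde
Product: 22 ethyl (E)-3-[3,5-dimethoxy-4-(triisopropylsilyloxy)phenyl]prop-2-enoate
Conditions: Ph3P=CHCO2Et, toluene, 80 °C
Reagents that add atoms: ethyl (triphenylphosphoranylidene)acetate, CCOC(=O)C=P(c1ccccc1)(c1ccccc1)c1ccccc1
Why: Wittig olefination with a stabilised ylide, which gives the E enoate under neutral conditions that do not endanger the aryl silyl ether.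

Step 14
Reactants: 22 ethyl (E)-enoate
Product: 23 (E)-3-[3,5-dimethoxy-4-(triisopropylsilyloxy)phenyl]prop-2-en-1-ol
Conditions: i-Bu2AlH (2.2 equiv), CH2Cl2, −78 °C; aq potassium sodium tartrate
Reagents that add atoms: none
Why: 1,2-Reduction of the enoate with i-Bu2AlH, which gives the allylic alcohol and leaves the E alkene unchanged.

Step 15
Reactants: 23 silylated sinapyl alcohol
Product: 24 (E)-[4-(3-bromoprop-1-enyl)-2,6-dimethoxyphenoxy]triisopropylsilane
Conditions: CBr4, PPh3, CH2Cl2, 0 °C; used at once
Reagents that add atoms: tetrabromomethane, BrC(Br)(Br)Br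
Why: Appel bromination, which displaces the primary allylic alcohol through its alkoxyphosphonium salt under almost neutral conditions and keeps the alkene geometry.

Step 16
Reactants: 19 epoxy alcohol; 24 silylated sinapyl bromide
Product: 26 epoxy sinapyl ether (7S,8R,7''R,8''S) with E alkene, via sodium alkoxide 25 (not isolated)
Conditions: NaH, THF–DMF, 0 °C; then 24, Bu4NI (cat.), 0 °C → rt
Reagents that add atoms: none
Why: Williamson ether synthesis, known for epoxy carbinols of this type with cinnamyl bromides, in which the C7 alkoxide attacks the primary allylic bromide by SN2 without touching a stereocentre, while the cold aprotic medium keeps epoxide migration slow and the TIPS ethers resist the alkoxide.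

Step 17
Reactants: 26 epoxy sinapyl ether
Product: 29 fully silylated derivative of the target (7R,8S,7'R,8'S,7''R,8''S), via bis-titanated tetrahydrofuran 27 (not isolated), via benzylic iodide 28 (not isolated)
Conditions: Cp2TiCl2 (2.5 equiv), Zn dust, THF, rt (gives Cp2TiCl), added slowly to 26 in THF, rt; then I2 (1.3 equiv), rt → 45 °C; aq NaH2PO4, Na2S2O3
Reagents that add atoms: none
Why: Cp2TiCl (trivalent titanium) transfers one electron to the epoxide and the C8–O bond breaks, which leaves the secondary C8 radical and a C9 titanium alkoxide and erases the epoxide configuration at C8. The radical adds to C8' of the E alkene in a 5-exo-trig closure of ring 1 (C7–O–C9'–C8'–C8) because this puts the new radical on benzylic C7', a second Cp2TiCl caps C7' to give 27, I2 turns the C7'–Ti bond into the benzylic iodide 28, and the C9 alkoxide displaces iodide in a 5-exo-tet closure of ring 2 (C7'–O–C9–C8–C8'). The closest known reaction type is the Cp2TiCl-mediated reductive epoxide opening and radical cyclisation of epoxy cinnamyl ethers with iodine-induced etherification, which is established for simple furofuran lignans. C8 is controlled by C7, since ring B lies pseudo-equatorial in the chair-like transition state and the CH2O[Ti] arm ends up trans to it; C8' is controlled by the cis preference of 1-substituted hexenyl radicals and by the fact that only the isomer with C9 and C7' cis can bridge; C7' is controlled by the bicycle, since the loose benzylic iodide or ion pair closes with the syringyl ring on the convex face whatever its own configuration. The step needs regioselective C8–O cleavage, secured by the higher stability of the secondary radical, and cyclisation faster than capture of the C8 radical by titanium (which would end in deoxygenation), secured by the styrene-type acceptor and by the slow addition of Cp2TiCl. Silyl ethers, aryl ethers and the C7''/C8'' centres are inert to these neutral conditions.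

Step 18
Reactants: 29 fully silylated derivative of the target
Product: 30 target
Conditions: Bu4NF (6 equiv), AcOH (6 equiv), THF, 0 °C → rt
Reagents that add atoms: none
Why: Fluoride-mediated desilylation, which cleaves all four Si–O bonds at silicon so that no stereocentre is touched, while the AcOH buffer keeps the freed phenols protonated and no acid strong enough to ionise C7, C7' or C7'' is present.

Compound list
1 | 4-bromo-2-methoxyphenol | COc1cc(Br)ccc1O | starting material
2 | bromoacetic acid | OC(=O)CBr | starting material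
3 | (4-bromo-2-methoxyphenoxy)acetic acid | COc1cc(Br)ccc1OCC(=O)O | intermediate
4 | (R)-4-benzyl-1,3-oxazolidin-2-one | O=C1N[C@H](Cc2ccccc2)CO1 | starting material
5 | (4-bromo-2-methoxyphenoxy)acetic pivalic anhydride | COc1cc(Br)ccc1OCC(=O)OC(=O)C(C)(C)C | intermediate
6 | (4R)-4-benzyl-3-[(4-bromo-2-methoxyphenoxy)acetyl]-1,3-oxazolidin-2-one | COc1cc(Br)ccc1OCC(=O)N1C(=O)OC[C@H]1Cc1ccccc1 | intermediate
7 | vanillin | COc1cc(C=O)ccc1O | starting material
8 | 3-methoxy-4-(triisopropylsilyloxy)benzaldehyde | COc1cc(C=O)ccc1O[Si](C(C)C)(C(C)C)C(C)C | intermediate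
9 | Z dibutylboron enolate of 6 | CCCCB(CCCC)O/C(=C\Oc1ccc(Br)cc1OC)N1C(=O)OC[C@H]1Cc1ccccc1 | intermediate
10 | syn aldol adduct (2R,3S; auxiliary 4R) | COc1cc([C@H](O)[C@H](C(=O)N2C(=O)OC[C@H]2Cc2ccccc2)Oc2ccc(Br)cc2OC)ccc1O[Si](C(C)C)(C(C)C)C(C)C | intermediate
11 | threo diol (7''S,8''S) | COc1cc([C@H](O)[C@H](CO)Oc2ccc(Br)cc2OC)ccc1O[Si](C(C)C)(C(C)C)C(C)C | intermediate
12 | threo C9'' TBS ether (7''S,8''S) | COc1cc([C@H](O)[C@H](CO[Si](C)(C)C(C)(C)C)Oc2ccc(Br)cc2OC)ccc1O[Si](C(C)C)(C(C)C)C(C)C | intermediate
13 | erythro C7'' 4-nitrobenzoate (7''R,8''S) | COc1cc([C@@H](OC(=O)c2ccc(cc2)[N+](=O)[O-])[C@H](CO[Si](C)(C)C(C)(C)C)Oc2ccc(Br)cc2OC)ccc1O[Si](C(C)C)(C(C)C)C(C)C | intermediate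
14 | erythro alcohol (7''R,8''S) | COc1cc([C@@H](O)[C@H](CO[Si](C)(C)C(C)(C)C)Oc2ccc(Br)cc2OC)ccc1O[Si](C(C)C)(C(C)C)C(C)C | intermediate
15 | erythro bis-TBS aryl bromide (7''R,8''S) | COc1cc([C@@H](O[Si](C)(C)C(C)(C)C)[C@H](CO[Si](C)(C)C(C)(C)C)Oc2ccc(Br)cc2OC)ccc1O[Si](C(C)C)(C(C)C)C(C)C | intermediate
16 | acrolein | C=CC=O | starting material
17 | aryllithium from 15 (lithium at C1 of ring B) | COc1cc([C@@H](O[Si](C)(C)C(C)(C)C)[C@H](CO[Si](C)(C)C(C)(C)C)Oc2ccc([Li])cc2OC)ccc1O[Si](C(C)C)(C(C)C)C(C)C | intermediate
18 | allylic alcohol, both C7 epimers (C7 left open in the SMILES) | COc1cc([C@@H](O[Si](C)(C)C(C)(C)C)[C@H](CO[Si](C)(C)C(C)(C)C)Oc2ccc(C(O)C=C)cc2OC)ccc1O[Si](C(C)C)(C(C)C)C(C)C | intermediate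
19 | epoxy alcohol (7S,8R,7''R,8''S) | COc1cc([C@@H](O[Si](C)(C)C(C)(C)C)[C@H](CO[Si](C)(C)C(C)(C)C)Oc2ccc([C@H](O)[C@H]3CO3)cc2OC)ccc1O[Si](C(C)C)(C(C)C)C(C)C | intermediate
20 | syringaldehyde | COc1cc(C=O)cc(OC)c1O | starting material
21 | 3,5-dimethoxy-4-(triisopropylsilyloxy)benzaldehyde | COc1cc(C=O)cc(OC)c1O[Si](C(C)C)(C(C)C)C(C)C | intermediate
22 | ethyl (E)-3-[3,5-dimethoxy-4-(triisopropylsilyloxy)phenyl]prop-2-enoate | CCOC(=O)/C=C/c1cc(OC)c(O[Si](C(C)C)(C(C)C)C(C)C)c(OC)c1 | intermediate
23 | (E)-3-[3,5-dimethoxy-4-(triisopropylsilyloxy)phenyl]prop-2-en-1-ol | OC/C=C/c1cc(OC)c(O[Si](C(C)C)(C(C)C)C(C)C)c(OC)c1 | intermediate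
24 | (E)-[4-(3-bromoprop-1-enyl)-2,6-dimethoxyphenoxy]triisopropylsilane | BrC/C=C/c1cc(OC)c(O[Si](C(C)C)(C(C)C)C(C)C)c(OC)c1 | intermediate
25 | sodium C7 alkoxide of 19 | COc1cc([C@@H](O[Si](C)(C)C(C)(C)C)[C@H](CO[Si](C)(C)C(C)(C)C)Oc2ccc([C@H]([O-])[C@H]3CO3)cc2OC)ccc1O[Si](C(C)C)(C(C)C)C(C)C.[Na+] | intermediate
26 | epoxy sinapyl ether, precursor of the key step (7S,8R,7''R,8''S; E alkene) | COc1cc([C@@H](O[Si](C)(C)C(C)(C)C)[C@H](CO[Si](C)(C)C(C)(C)C)Oc2ccc([C@H](OC/C=C/c3cc(OC)c(O[Si](C(C)C)(C(C)C)C(C)C)c(OC)c3)[C@H]3CO3)cc2OC)ccc1O[Si](C(C)C)(C(C)C)C(C)C | intermediate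
27 | bis-titanated tetrahydrofuran (7,8-trans, 8,8'-cis; C7'–TiCp2Cl of open configuration, C9–OTiCp2Cl) | COc1cc([C@@H](O[Si](C)(C)C(C)(C)C)[C@H](CO[Si](C)(C)C(C)(C)C)Oc2ccc([C@@H]3OC[C@@H](C([Ti](Cl)(C4C=CC=C4)C4C=CC=C4)c4cc(OC)c(O[Si](C(C)C)(C(C)C)C(C)C)c(OC)c4)[C@H]3CO[Ti](Cl)(C4C=CC=C4)C4C=CC=C4)cc2OC)ccc1O[Si](C(C)C)(C(C)C)C(C)C | intermediate
28 | C7' benzylic iodide with C9–OTiCp2Cl (C7' of open configuration) | COc1cc([C@@H](O[Si](C)(C)C(C)(C)C)[C@H](CO[Si](C)(C)C(C)(C)C)Oc2ccc([C@@H]3OC[C@@H](C(I)c4cc(OC)c(O[Si](C(C)C)(C(C)C)C(C)C)c(OC)c4)[C@H]3CO[Ti](Cl)(C4C=CC=C4)C4C=CC=C4)cc2OC)ccc1O[Si](C(C)C)(C(C)C)C(C)C | intermediate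
29 | fully silylated derivative of the target (two aryl TIPS, two alkyl TBS; 7R,8S,7'R,8'S,7''R,8''S) | COc1cc([C@@H](O[Si](C)(C)C(C)(C)C)[C@H](CO[Si](C)(C)C(C)(C)C)Oc2ccc([C@@H]3OC[C@@H]4[C@H]3CO[C@H]4c3cc(OC)c(O[Si](C(C)C)(C(C)C)C(C)C)c(OC)c3)cc2OC)ccc1O[Si](C(C)C)(C(C)C)C(C)C | intermediate
30 | target | COc1cc([C@@H](O)[C@H](CO)Oc2ccc([C@@H]3OC[C@@H]4[C@H]3CO[C@H]4c3cc(OC)c(O)c(OC)c3)cc2OC)ccc1O | target

Total step count: 18.
Longest linear sequence: 13 steps (1, 2, 4–11, 16, 17, 18).

Steps most likely to fail

Step 17.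
- What may go wrong: the C8 radical may be captured by titanium before it cyclises. The selection between cis and trans at C8/C8' may be poor. The iodine stage may fail to turn C7' cleanly into a leaving group.
- Change of approach: the fallback separates the two ring closures and makes ring 2 by a polar, biomimetic step.
- Route: it sets out from 26.
  - Cp2TiCl as before, but with an aqueous NaH2PO4 quench instead of I2, should give the monocyclic hydroxymethyl benzyl tetrahydrofuran F1.
  - Bu4NF (2 equiv) and AcOH in THF at −20 °C should cleave only the two aryl TIPS ethers and give the bisphenol F2.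
  - Ag2O in CH2Cl2 should oxidise the 4-alkyl-2,6-dimethoxyphenol to the para-quinone methide F3.
  - The C9 hydroxyl adds to it 5-exo-trig and should give the furofuran bisphenol F4, with the syringyl ring on the convex face.
  - The conditions of step 18 then remove the two TBS groups, so the fallback comes back to the route at 30.

Step 7.
- What may go wrong: ionisation of the activated, electron-rich benzylic carbinol may compete with direct displacement and erode the inversion. Elimination toward C8'' may take over.
- Change of approach: the fallback delivers the oxygen from inside the molecule, so that ring geometry and not the mechanism decides the outcome.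
- Route: it sets out from 11.
  - Boc2O and N-methylimidazole in CH2Cl2 at 0 °C should acylate the primary hydroxyl and give the C9'' tert-butyl carbonate F5.
  - MsCl and Et3N at −30 °C activate the C7'' hydroxyl. The carbonate carbonyl oxygen attacks C7'' and isobutene is lost.
  - This should give the six-membered cyclic carbonate F6 as the trans (diequatorial, erythro) isomer, whether the closure is SN2 or runs through the cation.
  - K2CO3 in MeOH gives the erythro diol F7.
  - TBSOTf (2.5 equiv) with 2,6-lutidine brings the fallback back to the route at 15.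

Step 16.
- What may go wrong: the alkoxide may trigger epoxide migration or silyl transfer. The allylic bromide may decompose before it is alkylated.
- Change of approach: the fallback replaces the SN2 reaction by a π-allyl etherification on zerovalent palladium, without strong base and without the bromide.
- Route: it sets out from 23.
  - Ac2O and pyridine give the silylated sinapyl acetate F8.
  - F8 is coupled with 19 by Pd(OAc)2, 2-(di-tert-butylphosphino)biphenyl and Et2Zn (0.5 equiv) in THF at rt.
  - Attack of the zinc-bound oxygen at the unsubstituted allyl terminus should give the linear E ether, so the fallback comes back to the route at 26.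

Further compounds
F1 | step 17 | monocyclic hydroxymethyl benzyl tetrahydrofuran (7,8-trans, 8,8'-cis; C7' as CH2, C9–OH) | COc1cc([C@@H](O[Si](C)(C)C(C)(C)C)[C@H](CO[Si](C)(C)C(C)(C)C)Oc2ccc([C@@H]3OC[C@@H](Cc4cc(OC)c(O[Si](C(C)C)(C(C)C)C(C)C)c(OC)c4)[C@H]3CO)cc2OC)ccc1O[Si](C(C)C)(C(C)C)C(C)C
F2 | step 17 | bisphenol of F1 (both aryl TIPS removed) | COc1cc([C@@H](O[Si](C)(C)C(C)(C)C)[C@H](CO[Si](C)(C)C(C)(C)C)Oc2ccc([C@@H]3OC[C@@H](Cc4cc(OC)c(O)c(OC)c4)[C@H]3CO)cc2OC)ccc1O
F3 | step 17 | syringyl para-quinone methide (C7'=C1') | COc1cc([C@@H](O[Si](C)(C)C(C)(C)C)[C@H](CO[Si](C)(C)C(C)(C)C)Oc2ccc([C@@H]3OC[C@@H](C=C4C=C(OC)C(=O)C(OC)=C4)[C@H]3CO)cc2OC)ccc1O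
F4 | step 17 | furofuran bisphenol with 7'',9''-bis-TBS side chain | COc1cc([C@@H](O[Si](C)(C)C(C)(C)C)[C@H](CO[Si](C)(C)C(C)(C)C)Oc2ccc([C@@H]3OC[C@@H]4[C@H]3CO[C@H]4c3cc(OC)c(O)c(OC)c3)cc2OC)ccc1O
F5 | step 7 | threo C9'' tert-butyl carbonate (7''S,8''S) | COc1cc([C@H](O)[C@H](COC(=O)OC(C)(C)C)Oc2ccc(Br)cc2OC)ccc1O[Si](C(C)C)(C(C)C)C(C)C
F6 | step 7 | trans 4-aryl-5-aryloxy-1,3-dioxan-2-one (erythro cyclic carbonate) | COc1cc([C@H]3OC(=O)OC[C@@H]3Oc2ccc(Br)cc2OC)ccc1O[Si](C(C)C)(C(C)C)C(C)C
F7 | step 7 | erythro diol (7''R,8''S) | COc1cc([C@@H](O)[C@H](CO)Oc2ccc(Br)cc2OC)ccc1O[Si](C(C)C)(C(C)C)C(C)C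
F8 | step 16 | (E)-3-[3,5-dimethoxy-4-(triisopropylsilyloxy)phenyl]prop-2-enyl acetate | CC(=O)OC/C=C/c1cc(OC)c(O[Si](C(C)C)(C(C)C)C(C)C)c(OC)c1
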